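**Retrosynthetic overview**
1. The target comes from the protected flavanone 13 by one Lewis-acid deprotection (three O-benzyl groups and the chelated 5-O-methyl group).
2. The pyranone ring of the flavanone half is cut at O1–C2 and at C4–C4a, giving cinnamoyl chloride 9 and 3,5-dimethoxyphenol 10; forward, a [3+3] annulation (ortho-C-acylation, then enantioselective 6-endo oxa-Michael closure) builds this ring and C2 last.
3. Enabling feature: the flavanone A ring is a 1,3,5-trioxygenated benzene whose O1 and ring-fusion carbon C4a (ortho to O1, flanked by the 5-oxygen, para to 7-OMe) form an O,C-1,3-dinucleophile. It is matched by the acyl carbon C4 and β-carbon C2 of the cinnamoyl arm, and the C2-symmetric phenol 10 allows only one regiochemistry.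
4. 9 comes from aryl bromide 6 by Heck reaction with acrylic acid; the flavone pyranone ring of 6 comes from Claisen–Schmidt condensation and oxidative cyclisation; the diaryl ether is made first by SNAr.
5. Ring order: flavone C ring (step 3), then flavanone C ring (step 6).

Key step: step 6

Assumption: 2 and 4 are taken as catalogue building blocks, and step 6 is written for the catalyst pseudoenantiomer that gives the (2S) series; the sense is checked on a model chalcone.

**Route**

Step 1
Reactants: 1 4-fluorobenzaldehyde; 2 2-(benzyloxy)-5-bromophenol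
Product: 3 4-[2-(benzyloxy)-5-bromophenoxy]benzaldehyde
Conditions: K2CO3, DMF, 110 °C
Reagents that add atoms: none
Why: SNAr of the phenoxide on the para-formyl-activated aryl fluoride should give the diaryl ether, with the aryl bromide inert under these conditions.

Step 2
Reactants: 3 4-[2-(benzyloxy)-5-bromophenoxy]benzaldehyde; 4 1-[2,4-bis(benzyloxy)-6-hydroxyphenyl]ethan-1-one
Product: 5 (E)-1-[2,4-bis(benzyloxy)-6-hydroxyphenyl]-3-{4-[2-(benzyloxy)-5-bromophenoxy]phenyl}prop-2-en-1-one
Conditions: KOH, EtOH/THF, rt; then aq. HCl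
Reagents that add atoms: none
Why: Claisen–Schmidt condensation, in which only the acetophenone can enolise and E1cB dehydration should give the E-enone.

Step 3
Reactants: 5 (E)-1-[2,4-bis(benzyloxy)-6-hydroxyphenyl]-3-{4-[2-(benzyloxy)-5-bromophenoxy]phenyl}prop-2-en-1-one
Product: 6 5,7-bis(benzyloxy)-2-{4-[2-(benzyloxy)-5-bromophenoxy]phenyl}-4H-chromen-4-one
Conditions: I2 (10 mol%), DMSO, 130 °C
Reagents that add atoms: none
Why: Iodine-catalysed oxidative cyclisation of a 2'-hydroxychalcone (oxa-Michael closure, α-iodination and HI loss, with DMSO as terminal oxidant) should give the flavone.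

Step 4
Reactants: 6 5,7-bis(benzyloxy)-2-{4-[2-(benzyloxy)-5-bromophenoxy]phenyl}-4H-chromen-4-one; 7 acrylic acid
Product: 8 (E)-3-{4-(benzyloxy)-3-[4-(5,7-bis(benzyloxy)-4-oxo-4H-chromen-2-yl)phenoxy]phenyl}prop-2-enoic acid
Conditions: Pd(OAc)2 (5 mol%), P(o-tol)3, Et3N, DMF, 100 °C; then aq. HCl
Reagents that add atoms: none
Why: Mizoroki–Heck coupling of the aryl bromide with acrylic acid, in which syn-β-hydride elimination should give the E-cinnamic acid.

Step 5
Reactants: 8 (E)-3-{4-(benzyloxy)-3-[4-(5,7-bis(benzyloxy)-4-oxo-4H-chromen-2-yl)phenoxy]phenyl}prop-2-enoic acid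
Product: 9 (E)-3-{4-(benzyloxy)-3-[4-(5,7-bis(benzyloxy)-4-oxo-4H-chromen-2-yl)phenoxy]phenyl}prop-2-enoyl chloride
Conditions: 1-chloro-N,N,2-trimethylprop-1-en-1-amine, CH2Cl2, 0 °C → rt; evaporated and used crude
Reagents that add atoms: 1-chloro-N,N,2-trimethylprop-1-en-1-amine (Ghosez reagent), CC(C)=C(Cl)N(C)C
Why: Acid chloride formation with an α-chloroenamine runs under neutral conditions and should leave the flavone carbonyl and the benzyl ethers untouched.

Step 6
Reactants: 9 (E)-3-{4-(benzyloxy)-3-[4-(5,7-bis(benzyloxy)-4-oxo-4H-chromen-2-yl)phenoxy]phenyl}prop-2-enoyl chloride; 10 3,5-dimethoxyphenol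
Product: 13 (2S)-2-{4-(benzyloxy)-3-[4-(5,7-bis(benzyloxy)-4-oxo-4H-chromen-2-yl)phenoxy]phenyl}-5,7-dimethoxychroman-4-one, via bromomagnesium 3,5-dimethoxyphenoxide 11 (not isolated), via 2'-hydroxychalcone 12 (not isolated)
Conditions: 10 (2.4 equiv), EtMgBr (2.3 equiv), Et2O/toluene, 0 °C → rt; 9, toluene/CH2Cl2, 0 °C → rt; AcOH, Mg salts filtered off; cinchona thiourea (9-amino-9-deoxy-epi-quinidine or -epi-quinine 3,5-bis(trifluoromethyl)phenylthiourea, 10 mol%, whichever series gives (2S)-13), toluene, 0 °C → rt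
Reagents that add atoms: ethylmagnesium bromide, CC[Mg]Br (Mg and Br appear in intermediate 11 only, none in 13)
Why: Proposed new method: phenoxide 11 binds the acyl chloride at magnesium and delivers the acyl carbon through a six-membered chelate to its ortho carbon (C4–C4a bond; closest known type: metal-template ortho-acylation of phenoxymagnesium halides with acyl chlorides), and tautomerisation gives the magnesium chelate of chalcone 12. After release of 12 with AcOH, the bifunctional cinchona thiourea closes the pyranone ring by 6-endo-trig oxa-Michael addition of the 2'-OH to the enone (O1–C2 bond; closest known type: cinchona-thiourea- and cinchona-base-catalysed cyclisation of 2'-hydroxychalcones to flavanones). What is new is the telescoping of both events into one annulation and the reliance on catalyst control for a chalcone without an activating ester. C2, the only new stereocenter, is set by the catalyst: the thiourea N–H groups hold the ketone oxygen while the quinuclidine deprotonates the phenol and guides it onto one face of the β-carbon, intended to be the face giving 2S. The step needs C-acylation instead of O-acylation or conjugate C-alkylation, ortho instead of para attack and catalysed instead of spontaneous ring closure; the magnesium template, the C2 symmetry of 10 (both ortho carbons identical, para carbon out of reach of the chelate) and the 2'-OH···O=C hydrogen bond of 12, which has no second free OH, should secure these. The 6'-methoxy group twists the enone out of the aryl plane, so ring closure should lie far on the flavanone side and the kinetic selectivity should not be eroded by reopening.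

Step 7
Reactants: 13 (2S)-2-{4-(benzyloxy)-3-[4-(5,7-bis(benzyloxy)-4-oxo-4H-chromen-2-yl)phenoxy]phenyl}-5,7-dimethoxychroman-4-one
Product: 14 (2S)-2-{3-[4-(5,7-dihydroxy-4-oxo-4H-chromen-2-yl)phenoxy]-4-hydroxyphenyl}-5-hydroxy-7-methoxychroman-4-one
Conditions: BCl3 (1 M in CH2Cl2), pentamethylbenzene, CH2Cl2, −78 → 0 °C; MeOH quench, pH 7 work-up
Reagents that add atoms: none
Why: BCl3 with pentamethylbenzene as cation scavenger should cleave the three aryl benzyl ethers, and chelation between C4=O and the peri 5-OMe should direct demethylation to that group alone, leaving the 7-OMe; the non-basic conditions should not epimerise C2.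

**Compound list**
1 | 4-fluorobenzaldehyde | O=Cc1ccc(F)cc1 | starting material
2 | 2-(benzyloxy)-5-bromophenol | Oc1cc(Br)ccc1OCc1ccccc1 | starting material
3 | 4-[2-(benzyloxy)-5-bromophenoxy]benzaldehyde | O=Cc1ccc(Oc2cc(Br)ccc2OCc2ccccc2)cc1 | intermediate
4 | 1-[2,4-bis(benzyloxy)-6-hydroxyphenyl]ethan-1-one | CC(=O)c1c(O)cc(OCc2ccccc2)cc1OCc1ccccc1 | starting material
5 | (E)-1-[2,4-bis(benzyloxy)-6-hydroxyphenyl]-3-{4-[2-(benzyloxy)-5-bromophenoxy]phenyl}prop-2-en-1-one | O=C(/C=C/c1ccc(Oc2cc(Br)ccc2OCc2ccccc2)cc1)c1c(O)cc(OCc2ccccc2)cc1OCc1ccccc1 | intermediate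
6 | 5,7-bis(benzyloxy)-2-{4-[2-(benzyloxy)-5-bromophenoxy]phenyl}-4H-chromen-4-one | O=c1cc(-c2ccc(Oc3cc(Br)ccc3OCc3ccccc3)cc2)oc2cc(OCc3ccccc3)cc(OCc3ccccc3)c12 | intermediate
7 | acrylic acid | C=CC(=O)O | starting material
8 | (E)-3-{4-(benzyloxy)-3-[4-(5,7-bis(benzyloxy)-4-oxo-4H-chromen-2-yl)phenoxy]phenyl}prop-2-enoic acid | OC(=O)/C=C/c1ccc(OCc2ccccc2)c(Oc2ccc(-c3cc(=O)c4c(OCc5ccccc5)cc(OCc5ccccc5)cc4o3)cc2)c1 | intermediate
9 | (E)-3-{4-(benzyloxy)-3-[4-(5,7-bis(benzyloxy)-4-oxo-4H-chromen-2-yl)phenoxy]phenyl}prop-2-enoyl chloride | O=C(Cl)/C=C/c1ccc(OCc2ccccc2)c(Oc2ccc(-c3cc(=O)c4c(OCc5ccccc5)cc(OCc5ccccc5)cc4o3)cc2)c1 | intermediate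
10 | 3,5-dimethoxyphenol | COc1cc(O)cc(OC)c1 | starting material
11 | bromomagnesium 3,5-dimethoxyphenoxide | COc1cc(OC)cc(O[Mg]Br)c1 | intermediate
12 | (E)-3-{4-(benzyloxy)-3-[4-(5,7-bis(benzyloxy)-4-oxo-4H-chromen-2-yl)phenoxy]phenyl}-1-(2-hydroxy-4,6-dimethoxyphenyl)prop-2-en-1-one | COc1cc(O)c(C(=O)/C=C/c2ccc(OCc3ccccc3)c(Oc3ccc(-c4cc(=O)c5c(OCc6ccccc6)cc(OCc6ccccc6)cc5o4)cc3)c2)c(OC)c1 | intermediate
13 | (2S)-2-{4-(benzyloxy)-3-[4-(5,7-bis(benzyloxy)-4-oxo-4H-chromen-2-yl)phenoxy]phenyl}-5,7-dimethoxychroman-4-one | COc1cc(OC)c2c(c1)O[C@H](c1ccc(OCc3ccccc3)c(Oc3ccc(-c4cc(=O)c5c(OCc6ccccc6)cc(OCc6ccccc6)cc5o4)cc3)c1)CC2=O | intermediate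
14 | (2S)-2-{3-[4-(5,7-dihydroxy-4-oxo-4H-chromen-2-yl)phenoxy]-4-hydroxyphenyl}-5-hydroxy-7-methoxychroman-4-one | COc1cc(O)c2c(c1)O[C@H](c1ccc(O)c(Oc3ccc(-c4cc(=O)c5c(O)cc(O)cc5o4)cc3)c1)CC2=O | target

**Count**
Total steps: 7. Longest linear sequence: 7 (steps 1 to 7).

**Steps most likely to fail**

Step 6 (Proposed new method). What may go wrong: O-acylation of the phenoxide or attack at the β-carbon may outrun the templated C-acylation, facial discrimination in the ring closure of the ester-free chalcone may be insufficient, or selectivity may be lost by reversible ring opening. The fallback uses known chemistry and forms the C2–aryl bond instead; it sets out from 6 and comes back at 13. Pd-catalysed borylation of 6 with tetrahydroxydiboron (XPhos Pd G2, KOAc, EtOH, 80 °C) gives {4-(benzyloxy)-3-[4-(5,7-bis(benzyloxy)-4-oxo-4H-chromen-2-yl)phenoxy]phenyl}boronic acid F1. Commercial 1-(2-hydroxy-4,6-dimethoxyphenyl)ethanone is condensed with DMF dimethyl acetal to the enaminone (E)-3-(dimethylamino)-1-(2-hydroxy-4,6-dimethoxyphenyl)prop-2-en-1-one F2, which closes with acid to 5,7-dimethoxy-4H-chromen-4-one F3. Asymmetric conjugate addition of F1 to F3 (Pd(OCOCF3)2, t-BuPyOX of the hand that gives 2S, NH4PF6, H2O, ClCH2CH2Cl, 60 °C) should then give 13; the 2-aryl-substituted flavone unit is a far poorer acceptor than F3 and should stay untouched.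

Step 7. What may go wrong: Lewis-acid-induced opening of the pyranone ring with loss of configuration at C2, incomplete debenzylation, or loss of the 7-O-methyl group. The fallback separates the two deprotections; it sets out from 13 and comes back at 14. Neutral hydrogenolysis (H2, Pd/C, THF/EtOAc, rt) removes the three benzyl groups to give (2S)-2-{3-[4-(5,7-dihydroxy-4-oxo-4H-chromen-2-yl)phenoxy]-4-hydroxyphenyl}-5,7-dimethoxychroman-4-one F4. Chelation-directed demethylation of F4 with MgI2 etherate (THF/toluene, 60 °C) should then cleave only the 5-OMe.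

Step 3. What may go wrong: HI formed in the flask may cleave the peri 5-O-benzyl ether or the electron-rich rings may be iodinated at 130 °C. The fallback avoids iodine; it sets out from 5 and comes back at 6. NaOAc in refluxing EtOH closes 5 to racemic 5,7-bis(benzyloxy)-2-{4-[2-(benzyloxy)-5-bromophenoxy]phenyl}chroman-4-one F5, and DDQ in refluxing dioxane dehydrogenates F5 to 6.

**Further compounds**
F1 | step 6 | {4-(benzyloxy)-3-[4-(5,7-bis(benzyloxy)-4-oxo-4H-chromen-2-yl)phenoxy]phenyl}boronic acid | OB(O)c1ccc(OCc2ccccc2)c(Oc2ccc(-c3cc(=O)c4c(OCc5ccccc5)cc(OCc5ccccc5)cc4o3)cc2)c1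
F2 | step 6 | (E)-3-(dimethylamino)-1-(2-hydroxy-4,6-dimethoxyphenyl)prop-2-en-1-one | CN(C)/C=C/C(=O)c1c(O)cc(OC)cc1OC
F3 | step 6 | 5,7-dimethoxy-4H-chromen-4-one | COc1cc(OC)c2c(c1)occc2=O
F4 | step 7 | (2S)-2-{3-[4-(5,7-dihydroxy-4-oxo-4H-chromen-2-yl)phenoxy]-4-hydroxyphenyl}-5,7-dimethoxychroman-4-one | COc1cc(OC)c2c(c1)O[C@H](c1ccc(O)c(Oc3ccc(-c4cc(=O)c5c(O)cc(O)cc5o4)cc3)c1)CC2=O
F5 | step 3 | rac-5,7-bis(benzyloxy)-2-{4-[2-(benzyloxy)-5-bromophenoxy]phenyl}chroman-4-one | O=C1CC(c2ccc(Oc3cc(Br)ccc3OCc3ccccc3)cc2)Oc2cc(OCc3ccccc3)cc(OCc3ccccc3)c12
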